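This closed, stirred vessel keeps the gas at a saturation concentration of 2.7 mM, none of it dissolved at the start, and I want the electrophile consumed at three charges of protonated nucleophile.

the same everywhere: gas 2.7 mM (held)
- midnight: electrophile 9.4 mM; protonated nucleophile 35 mM; run made earlier
- noon: electrophile 7 mM; protonated nucleophile 35 mM; run made earlier
- west: electrophile 14 mM; protonated nucleophile 35.0 mM; time 1.0 h
- east: electrophile 14 mM; protonated nucleophile 52.0 mM; time 1.0 h
- north-east: electrophile 14 mM; protonated nucleophile 79.0 mM; time 1.0 h

| run | time / min | electrophile / % | target / % |
|---|---|---|---|
| midnight | 1.00 | 99.7 | 0 |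
| midnight | 1.50 | 99.2 | 0.6 |
| midnight | 2.50 | 99.5 | 0.1 |
| midnight | 4.00 | 99.3 | 0.7 |
| midnight | 8.00 | 97.5 | 1.7 |
| midnight | 12.0 | 96.0 | 2.6 |
| noon | 0.833 | 99.7 | 0.1 |
| noon | 2.50 | 99.6 | 0.6 |
| noon | 4.00 | 99.6 | 1.1 |
| noon | 6.00 | 98.4 | 1.3 |
| noon | 10.0 | 97.1 | 2.8 |
| noon | 12.0 | 96.0 | 3.0 |

(each reading ± 0.3 percentage points)

- part of the electrophile that has reacted at the end, west
- part of the electrophile that has reacted at the end, east
- part of the electrophile that has reacted at the end, north-east
- what raising the concentration of protonated nucleophile from its lowest to its highest value here does to the part of the electrophile that has reacted (changes below 5 percentage points count as none) (it falls / no change / it rises)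

- what was read earlier has a scatter of 0.3 percentage points, one standard deviation
- at the start none of the gas is in solution

Electrophile is the limiting reagent, so I write its balance: its loss equals a specific rate s times [electrophile]. Midnight and noon, charged at 9.4 mM and 7 mM, both read 96.0% left at 12.0 min, so within the scatter s does not follow [electrophile]. At that time they give 0.0408 for the exposure, the natural logarithm of electrophile charged over electrophile left.

Two extremes can be done in the head. If s stays constant, exposure grows with time, and west at 1.0 h reaches 0.204, or 18.5% reacted. If s grows in proportion to time, exposure grows with its square, and west reaches 1.02, or 63.9% reacted. The readings lie between: the power of time reads 1.60 in midnight from 4.00 min and 1.34 in noon from 6.00 min. I take the midway power, 3/2.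

No run varied [protonated nucleophile]. I expect its order between zero and one, and if it parts into two species, the free form follows the square root, so I assume that. My reckoning gives 0.456 for west, hence 36.6%, then 42.7% for east and 49.6% for north-east.

The forecast says 21%, 28% and 38%, lower than mine, and also that the part reacted rises: it rises. Of its step to higher charges it says: "This extrapolation is the main uncertainty".

The flask gives 36.3% in west, 42.8% in east and 50.4% in north-east, so on the trend the answer is: it rises, by 14 percentage points, and that gap between north-east and west is owed to the difference in concentration of protonated nucleophile.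

    acid set free → by-product carried off (k = 0.240 min⁻¹)
    electrophile + nucleophile → acid set free + target (k = 1.00 M⁻¹ min⁻¹)
    nucleophile + acid set free ⇌ protonated nucleophile, settled at all times (K = 9000 M⁻¹)
    acid set free + free base ⇌ salt of the base (K = 3.40 × 10⁵ M⁻¹, k = 5.30 M⁻¹ min⁻¹)
    gas ⇌ free base, rate k5*(csat - [free base]) (kL = 0.0360 min⁻¹)
    electrophile + target → side product (k = 4.20 M⁻¹ min⁻¹)

West reaches an exposure of 0.451, against my 0.456. Part of what lifts s is the loss of acid set free to by-product carried off: the west run without that step stands at 14.7% reacted, not 36.3%. Read at 4.0 h, the same west flask has by my power law 97.4% reacted, and the flask itself stands at 95.3%.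

The readings are calculated with constants of no real substance; scatter was added.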